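**Plan**
- **Feature:** ring B and the 2,2-dimethylpyran share the C4a–C8a bond, and C8a (bearing O1) is the direct neighbour of C8 (bearing OH). C8a can therefore begin as the O–CH= carbon of a dihydropyran-4-one and C8 as a carboxyl carbon.
- **Cuts:** C3=C4 is traced back to a C4 ketone, and ring B is then opened at C8–C8a to a (Z)-3,5-dienoic acid. The acid is cut at C7–C8 (CO), C4a–C5 (cross-coupling) and C6–CH2 of the propyl chain (carbometalation). The side fragments are cut at aryl–CH2 and alkyne–prenyl.
- **Forward:** the pyran ring is made first. The ring A chain, the prenylated propargyl alcohol and the iodopyranone are joined in one three-component step, and CO then supplies C8. Ring B closes last from a dienylketene, and ketone-to-alkene adjustment and desilylation finish the synthesis.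
- **Stereochemistry:** the target has no stereocentre. The only element to control is the Z geometry of C5=C6 in the open chain, which is set by anti carbomagnesiation through a magnesium alkoxide chelate and is absorbed into ring B.

Key step: step 10

Remark: the chromene numbering of the target (O1, C2, C3, C4, C4a, C5 to C8, C8a) is kept for the same atoms in all precursors. 4-Bromo-3-methoxyphenol is assumed to be the most direct commercial source of ring A.

Step 1
Reactants: 1 4-bromo-3-methoxyphenol
Product: 2 (4-bromo-3-methoxyphenoxy)triisopropylsilane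
Conditions: TIPSCl, imidazole, DMF, rt
Reagents that add atoms: triisopropylsilyl chloride, CC(C)[Si](Cl)(C(C)C)C(C)C
Why: Imidazole-promoted silylation of a phenol gives a bulky aryl silyl ether that should withstand the magnesium, zinc, palladium and hydride reagents to come and leaves with fluoride at the end.

Step 2
Reactants: 2 (4-bromo-3-methoxyphenoxy)triisopropylsilane; 3 1-bromo-3-chloropropane
Product: 5 [4-(3-chloropropyl)-3-methoxyphenoxy]triisopropylsilane, via aryl Grignard reagent 4 (not isolated)
Conditions: Mg, THF, reflux; then 3 (1.5 equiv), Li2CuCl4 (3 mol %), THF, 0 °C to rt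
Reagents that add atoms: none
Why: Copper-catalysed cross-coupling of an aryl Grignard reagent with a primary alkyl halide should take place at the C–Br end of 3, since the C–Cl bond reacts far more slowly, and so installs the three-carbon chain with a halide ready for the next Grignard formation.

Step 3
Reactants: 6 propargyl alcohol; 7 prenyl bromide
Product: 8 6-methylhept-5-en-2-yn-1-ol
Conditions: CuI (10 mol %), K2CO3, Bu4NBr (10 mol %), DMF, rt
Reagents that add atoms: none
Why: In this copper-catalysed allylation of a terminal alkyne the copper acetylide formed under carbonate base should displace the primary allylic bromide mainly at its unsubstituted terminus, and the free hydroxyl is not alkylated under these conditions.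

Step 4
Reactants: 9 (E)-4-methoxybut-3-en-2-one; 10 acetone
Product: 12 2,2-dimethyl-2,3-dihydro-4H-pyran-4-one, via aldol adduct 11 (not isolated)
Conditions: LiN(iPr)2, THF, −78 °C; 10; AcOH (1 equiv), −78 °C; crude 11, CF3CO2H (20 mol %), CH2Cl2, rt
Reagents that add atoms: none
Why: Kinetic deprotonation of 9 at its methyl group and aldol addition to acetone should give 11, whose tertiary hydroxyl then adds to the β-methoxyenone under acid and expels methanol (oxa-Michael addition–elimination, 6-endo closure) to form the pyran ring.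

Step 5
Reactants: 12 2,2-dimethyl-2,3-dihydro-4H-pyran-4-one
Product: 13 5-iodo-2,2-dimethyl-2,3-dihydro-4H-pyran-4-one
Conditions: I2, pyridine, CH2Cl2, 0 °C to rt
Reagents that add atoms: iodine, II
Why: Pyridine-mediated α-iodination of an enone should place iodine on the α-carbon of the vinylogous ester (the future C4a), which is its nucleophilic vinylic position.

Step 6
Reactants: 5 [4-(3-chloropropyl)-3-methoxyphenoxy]triisopropylsilane; 8 6-methylhept-5-en-2-yn-1-ol; 13 5-iodo-2,2-dimethyl-2,3-dihydro-4H-pyran-4-one
Product: 18 (Z)-3-(2,2-dimethyl-4-oxo-3,4-dihydro-2H-pyran-5-yl)-6-methyl-2-{3-[2-methoxy-4-(triisopropylsilyloxy)phenyl]propyl}hepta-2,5-dien-1-ol, via propyl Grignard reagent 14 (not isolated), via magnesium alkoxide 15 (not isolated), via oxamagnesole chelate 16 (not isolated), via alkenylzinc chloride 17 (not isolated)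
Conditions: 5, Mg (I2-activated), THF, reflux; separately 8 (1.3 equiv), iPrMgCl (1.3 equiv), THF, 0 °C; combine, CuI (15 mol %), THF–toluene, rt to 45 °C; ZnCl2, 0 °C; 13, Pd2(dba)3 (2.5 mol %), P(2-furyl)3 (10 mol %), rt to 40 °C; aq NH4Cl
Reagents that add atoms: none
Why: Copper-catalysed anti carbomagnesiation of the propargylic alkoxide should put the ring A propyl group on the carbon next to CH2O (C6) and magnesium on the prenyl-bearing carbon (C5) inside five-membered chelate 16, which holds metal and CH2O cis, and transmetalation to zinc followed by Negishi coupling with α-iodoenone 13 proceeds with retention to give the Z tetrasubstituted alkene.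

Step 7
Reactants: 18 the (Z)-dienyl alcohol
Product: 19 (Z)-3-(2,2-dimethyl-4-oxo-3,4-dihydro-2H-pyran-5-yl)-6-methyl-2-{3-[2-methoxy-4-(triisopropylsilyloxy)phenyl]propyl}hepta-2,5-dien-1-yl methyl carbonate
Conditions: ClCO2Me, pyridine, CH2Cl2, 0 °C
Reagents that add atoms: methyl chloroformate, COC(=O)Cl
Why: Acylation of a primary allylic alcohol with a chloroformate under pyridine is mild enough to leave the vinylogous ester and the alkene geometry untouched and removes the hydroxyl that could add to C8a.

Step 8
Reactants: 19 the allylic methyl carbonate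
Product: 20 methyl (Z)-4-(2,2-dimethyl-4-oxo-3,4-dihydro-2H-pyran-5-yl)-7-methyl-3-{3-[2-methoxy-4-(triisopropylsilyloxy)phenyl]propyl}octa-3,6-dienoate
Conditions: Pd(PPh3)4 (5 mol %), CO (20 bar), THF, 50 °C
Reagents that add atoms: carbon monoxide, [C-]#[O+]
Why: In this palladium-catalysed decarboxylative carbonylation of an allylic carbonate, zerovalent palladium ionises 19 with loss of CO2, CO inserts at the unhindered CH2 terminus (C7) and the released methoxide captures the acyl complex, while the geometry should hold because syn–anti exchange would need a σ-bond from palladium to the fully substituted C5.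

Step 9
Reactants: 20 the methyl (Z)-3,5-dienoate
Product: 22 (Z)-4-(2,2-dimethyl-4-oxo-3,4-dihydro-2H-pyran-5-yl)-7-methyl-3-{3-[2-methoxy-4-(triisopropylsilyloxy)phenyl]propyl}octa-3,6-dienoic acid, via trimethylstannyl ester 21 (not isolated)
Conditions: Me3SnOH (5 equiv), ClCH2CH2Cl, 70 °C; then aq HCl (0.1 M) wash
Reagents that add atoms: trimethyltin hydroxide, C[Sn](C)(C)O
Why: Trimethyltin hydroxide cleaves unhindered methyl esters under nearly neutral conditions, which should spare the dihydropyranone, the aryl silyl ether and the β,γ position of the alkene, all of which aqueous hydroxide would endanger.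

Step 10
Reactants: 22 the (Z)-3,5-dienoic acid
Product: 27 2,2-dimethyl-5-(3-methylbut-2-enyl)-6-{3-[2-methoxy-4-(triisopropylsilyloxy)phenyl]propyl}-4-oxochroman-8-yl acetate, via mixed anhydride 23 (not isolated), via dienylketene 24 (not isolated), via cyclohexadienone 25 (not isolated), via phenol 26 (not isolated)
Conditions: Ac2O, NaOAc (2 equiv), 110 °C, Ar
Reagents that add atoms: acetic anhydride, CC(=O)OC(C)=O
Why: Acetic anhydride turns 22 into mixed anhydride 23, and acetate removes a proton from the C7 methylene, which is both allylic and α to the acyl group, so that acetic acid is lost and dienylketene 24 arises. In 24 the ketene C8=C7, the tetrasubstituted C6=C5 alkene and the pyranone alkene C4a=C8a form a cis-hexatriene, and the six-membered ring B closes in a thermally allowed disrotatory 6π electrocyclisation that makes the C8–C8a bond and gives dienone 25. The C8a hydrogen of 25 lies α to the new C8 carbonyl, so enolisation gives phenol 26, which the medium acetylates to 27, and the transient C8a centre of 25 disappears, so no stereocentre remains. The closest known reactions are the acetic anhydride–sodium acetate benzannulations of 3,5-dienoic acids and of Stobbe half-esters, which also close at the carbon next to oxygen in furans, and dienylketenes released from cyclohexadienones or cyclobutenones are known to ring-close with low barriers. The step needs the acetic acid arm and the pyranone cis on C5=C6, which step 6 secures, and C8a turns its hydrogen toward the inside of the triene with O1 pointing outward, so the closing termini are not crowded. C8a is the only sp2 carbon that can give a six-membered ring, the prenyl alkene lies trans to the ketene arm and cannot reach it, and capture of 24 by acetate merely returns 23.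

Step 11
Reactants: 27 the 8-acetoxychroman-4-one
Product: 28 rac-2,2-dimethyl-5-(3-methylbut-2-enyl)-6-{3-[2-methoxy-4-(triisopropylsilyloxy)phenyl]propyl}chromane-4,8-diol
Conditions: LiAlH4, THF, 0 °C; then H2O
Reagents that add atoms: none
Why: Hydride reduction takes the aryl ketone to the benzylic alcohol and cleaves the aryl acetate in the same operation, and the new C4 carbinol centre forms as a racemate, which is of no consequence because step 12 removes it.

Step 12
Reactants: 28 the chromane-4,8-diol
Product: 29 2,2-dimethyl-5-(3-methylbut-2-enyl)-6-{3-[2-methoxy-4-(triisopropylsilyloxy)phenyl]propyl}-2H-chromen-8-ol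
Conditions: TsOH·H2O (5 mol %), toluene, 60 °C
Reagents that add atoms: none
Why: Acid-catalysed E1 dehydration of a chroman-4-ol is a standard entry to 2,2-dimethylchromenes, since the C4 cation is stabilised by O1 through C8a and loses a C3 proton, whereas capture by the peri prenyl alkene would need an in-plane approach orthogonal to the empty orbital.

Step 13
Reactants: 29 the silylated chromenol
Product: 30 Kazinol N
Conditions: Bu4NF, AcOH, THF, 0 °C
Reagents that add atoms: none
Why: Fluoride cleaves the aryl silyl ether at low temperature, and the acetic acid buffer keeps both phenols protonated so that the chromene and the prenyl group meet neither strong base nor strong acid.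

**Compound list**
1 | 4-bromo-3-methoxyphenol | COc1cc(O)ccc1Br | starting material
2 | (4-bromo-3-methoxyphenoxy)triisopropylsilane | COc1cc(O[Si](C(C)C)(C(C)C)C(C)C)ccc1Br | intermediate
3 | 1-bromo-3-chloropropane | ClCCCBr | starting material
4 | 2-methoxy-4-(triisopropylsilyloxy)phenylmagnesium bromide | COc1cc(O[Si](C(C)C)(C(C)C)C(C)C)ccc1[Mg]Br | intermediate
5 | [4-(3-chloropropyl)-3-methoxyphenoxy]triisopropylsilane | COc1cc(O[Si](C(C)C)(C(C)C)C(C)C)ccc1CCCCl | intermediate
6 | propargyl alcohol | C#CCO | starting material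
7 | prenyl bromide | CC(C)=CCBr | starting material
8 | 6-methylhept-5-en-2-yn-1-ol | CC(C)=CCC#CCO | intermediate
9 | (E)-4-methoxybut-3-en-2-one | CO/C=C/C(C)=O | starting material
10 | acetone | CC(C)=O | starting material
11 | (E)-5-hydroxy-1-methoxy-5-methylhex-1-en-3-one | CO/C=C/C(=O)CC(C)(C)O | intermediate
12 | 2,2-dimethyl-2,3-dihydro-4H-pyran-4-one | CC1(C)CC(=O)C=CO1 | intermediate
13 | 5-iodo-2,2-dimethyl-2,3-dihydro-4H-pyran-4-one | CC1(C)CC(=O)C(I)=CO1 | intermediate
14 | 3-[2-methoxy-4-(triisopropylsilyloxy)phenyl]propylmagnesium chloride | COc1cc(O[Si](C(C)C)(C(C)C)C(C)C)ccc1CCC[Mg]Cl | intermediate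
15 | chloromagnesium 6-methylhept-5-en-2-yn-1-olate | CC(C)=CCC#CCO[Mg]Cl | intermediate
16 | 3-(3-methylbut-2-enyl)-4-{3-[2-methoxy-4-(triisopropylsilyloxy)phenyl]propyl}-2,5-dihydro-1,2-oxamagnesole | CC(C)=CCC1=C(CCCc2ccc(O[Si](C(C)C)(C(C)C)C(C)C)cc2OC)CO[Mg]1 | intermediate
17 | (Z)-alkenylzinc chloride, zinc on C5 cis to CH2O, oxygen as chloromagnesium alkoxide | Cl[Zn]/C(CC=C(C)C)=C(/CCCc1ccc(O[Si](C(C)C)(C(C)C)C(C)C)cc1OC)CO[Mg]Cl | intermediate
18 | (Z)-3-(2,2-dimethyl-4-oxo-3,4-dihydro-2H-pyran-5-yl)-6-methyl-2-{3-[2-methoxy-4-(triisopropylsilyloxy)phenyl]propyl}hepta-2,5-dien-1-ol | OC/C(CCCc1ccc(O[Si](C(C)C)(C(C)C)C(C)C)cc1OC)=C(/CC=C(C)C)C1=COC(C)(C)CC1=O | intermediate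
19 | methyl carbonate of 18, (Z) | COC(=O)OC/C(CCCc1ccc(O[Si](C(C)C)(C(C)C)C(C)C)cc1OC)=C(/CC=C(C)C)C1=COC(C)(C)CC1=O | intermediate
20 | methyl (Z)-4-(2,2-dimethyl-4-oxo-3,4-dihydro-2H-pyran-5-yl)-7-methyl-3-{3-[2-methoxy-4-(triisopropylsilyloxy)phenyl]propyl}octa-3,6-dienoate | COC(=O)C/C(CCCc1ccc(O[Si](C(C)C)(C(C)C)C(C)C)cc1OC)=C(/CC=C(C)C)C1=COC(C)(C)CC1=O | intermediate
21 | trimethylstannyl ester of 22, (Z) | C[Sn](C)(C)OC(=O)C/C(CCCc1ccc(O[Si](C(C)C)(C(C)C)C(C)C)cc1OC)=C(/CC=C(C)C)C1=COC(C)(C)CC1=O | intermediate
22 | (Z)-4-(2,2-dimethyl-4-oxo-3,4-dihydro-2H-pyran-5-yl)-7-methyl-3-{3-[2-methoxy-4-(triisopropylsilyloxy)phenyl]propyl}octa-3,6-dienoic acid | OC(=O)C/C(CCCc1ccc(O[Si](C(C)C)(C(C)C)C(C)C)cc1OC)=C(/CC=C(C)C)C1=COC(C)(C)CC1=O | intermediate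
23 | acetic mixed anhydride of 22, (Z) | CC(=O)OC(=O)C/C(CCCc1ccc(O[Si](C(C)C)(C(C)C)C(C)C)cc1OC)=C(/CC=C(C)C)C1=COC(C)(C)CC1=O | intermediate
24 | (Z)-4-(2,2-dimethyl-4-oxo-3,4-dihydro-2H-pyran-5-yl)-7-methyl-3-{3-[2-methoxy-4-(triisopropylsilyloxy)phenyl]propyl}octa-1,3,6-trien-1-one (dienylketene) | O=C=C/C(CCCc1ccc(O[Si](C(C)C)(C(C)C)C(C)C)cc1OC)=C(/CC=C(C)C)C1=COC(C)(C)CC1=O | intermediate
25 | rac-2,2-dimethyl-5-(3-methylbut-2-enyl)-6-{3-[2-methoxy-4-(triisopropylsilyloxy)phenyl]propyl}-2,3-dihydrochromene-4,8(8aH)-dione | O=C1C=C(CCCc2ccc(O[Si](C(C)C)(C(C)C)C(C)C)cc2OC)C(CC=C(C)C)=C2C(=O)CC(C)(C)OC12 | intermediate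
26 | 8-hydroxy-2,2-dimethyl-5-(3-methylbut-2-enyl)-6-{3-[2-methoxy-4-(triisopropylsilyloxy)phenyl]propyl}chroman-4-one | Oc1cc(CCCc2ccc(O[Si](C(C)C)(C(C)C)C(C)C)cc2OC)c(CC=C(C)C)c2C(=O)CC(C)(C)Oc12 | intermediate
27 | 2,2-dimethyl-5-(3-methylbut-2-enyl)-6-{3-[2-methoxy-4-(triisopropylsilyloxy)phenyl]propyl}-4-oxochroman-8-yl acetate | CC(=O)Oc1cc(CCCc2ccc(O[Si](C(C)C)(C(C)C)C(C)C)cc2OC)c(CC=C(C)C)c2C(=O)CC(C)(C)Oc12 | intermediate
28 | rac-2,2-dimethyl-5-(3-methylbut-2-enyl)-6-{3-[2-methoxy-4-(triisopropylsilyloxy)phenyl]propyl}chromane-4,8-diol | Oc1cc(CCCc2ccc(O[Si](C(C)C)(C(C)C)C(C)C)cc2OC)c(CC=C(C)C)c2C(O)CC(C)(C)Oc12 | intermediate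
29 | 2,2-dimethyl-5-(3-methylbut-2-enyl)-6-{3-[2-methoxy-4-(triisopropylsilyloxy)phenyl]propyl}-2H-chromen-8-ol | Oc1cc(CCCc2ccc(O[Si](C(C)C)(C(C)C)C(C)C)cc2OC)c(CC=C(C)C)c2C=CC(C)(C)Oc12 | intermediate
30 | Kazinol N, 6-[3-(4-hydroxy-2-methoxyphenyl)propyl]-2,2-dimethyl-5-(3-methylbut-2-enyl)-2H-chromen-8-ol | COc1cc(O)ccc1CCCc1cc(O)c2c(c1CC=C(C)C)C=CC(C)(C)O2 | target

**Step count**
Total step count: 13.
Longest linear sequence: 10 steps (1, 2, 6, 7, 8, 9, 10, 11, 12, 13).

**Steps most likely to fail**

**Step 10.**
- Before the ketene forms, hot acetate may enolise C3 and expel O1 from C2, a β-elimination that opens the dihydropyranone.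
- It may also draw the C5=C6 alkene into conjugation with the carboxyl group.
- Closure onto the electron-poor β-carbon of the vinylogous ester may lag behind these processes.
- Exchange of the ring A silyl group for acetyl could also occur but would be harmless, since step 11 clears an acetate.

The fallback generates the same ketene without base or heat, by a Wolff rearrangement, and sets out from alcohol 18. MnO2 in CH2Cl2 should give the (Z)-enal F1. Pinnick oxidation (NaClO2, NaH2PO4, 2-methylbut-2-ene) should then give the (Z)-2-enoic acid F2. 1-Chloro-N,N,2-trimethylprop-1-en-1-amine should convert this into the acid chloride F3, and diazomethane with NEt3 should give the α-diazoketone F4. Irradiation at 365 nm in toluene at room temperature expels nitrogen, and the alkenyl group migrates to give ketene 24. This should close through 25 to phenol 26, where the fallback comes back to the route. Ac2O–pyridine converts 26 into 27.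

**Step 6.**
- Addition of a primary alkyl Grignard reagent to the internal, skipped enynol may be slow.
- The crowded alkenylzinc may transmetalate sluggishly in a pot that still holds copper and magnesium salts.
- The cis metal alkoxide may attack C8a of the newly attached pyranone during the coupling.

The fallback interrupts the sequence at chelate 16. Trapping with B(OMe)3 and a dilute HCl work-up should give the 1,2-oxaborol-2(5H)-ol F6, which can be isolated and purified. Suzuki–Miyaura coupling of F6 with iodide 13 (PdCl2(dppf), K3PO4, THF–H2O, 40 °C) then releases the alcohol only as the C4a–C5 bond forms. The fallback comes back to the route at 18.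

**Step 8.**
- The π-allylpalladium intermediate may lose the Z geometry through a σ-allyl form.
- It may undergo β-hydride elimination toward the prenyl or propyl CH2 to give trienes.
- It may collapse with methoxide to an allyl ether before CO inserts.

The fallback merges carbonylation and ring closure and sets out from alcohol 18. Ac2O–pyridine should give the allylic acetate F5. Palladium-catalysed cyclocarbonylation follows (PdCl2(PPh3)2, CO at 60 bar, Ac2O, NEt3, toluene, 140 °C), a reaction known for 2,4-pentadienyl acetates and 3-heteroarylallyl acetates. It should give the aryl acetate directly, so the fallback comes back to the route at 27. Loss of geometry is harmless here, because the allyl isomers interconvert and only the one with the acyl group cis to the pyranone can close.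

**Further compounds**
F1 | step 10 | (Z)-3-(2,2-dimethyl-4-oxo-3,4-dihydro-2H-pyran-5-yl)-6-methyl-2-{3-[2-methoxy-4-(triisopropylsilyloxy)phenyl]propyl}hepta-2,5-dienal | O=C/C(CCCc1ccc(O[Si](C(C)C)(C(C)C)C(C)C)cc1OC)=C(/CC=C(C)C)C1=COC(C)(C)CC1=O
F2 | step 10 | (Z)-3-(2,2-dimethyl-4-oxo-3,4-dihydro-2H-pyran-5-yl)-6-methyl-2-{3-[2-methoxy-4-(triisopropylsilyloxy)phenyl]propyl}hepta-2,5-dienoic acid | OC(=O)/C(CCCc1ccc(O[Si](C(C)C)(C(C)C)C(C)C)cc1OC)=C(/CC=C(C)C)C1=COC(C)(C)CC1=O
F3 | step 10 | acid chloride of F2, (Z) | ClC(=O)/C(CCCc1ccc(O[Si](C(C)C)(C(C)C)C(C)C)cc1OC)=C(/CC=C(C)C)C1=COC(C)(C)CC1=O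
F4 | step 10 | (Z)-1-diazo-4-(2,2-dimethyl-4-oxo-3,4-dihydro-2H-pyran-5-yl)-7-methyl-3-{3-[2-methoxy-4-(triisopropylsilyloxy)phenyl]propyl}octa-3,6-dien-2-one | [N-]=[N+]=CC(=O)/C(CCCc1ccc(O[Si](C(C)C)(C(C)C)C(C)C)cc1OC)=C(/CC=C(C)C)C1=COC(C)(C)CC1=O
F5 | step 8 | acetate of 18, (Z) | CC(=O)OC/C(CCCc1ccc(O[Si](C(C)C)(C(C)C)C(C)C)cc1OC)=C(/CC=C(C)C)C1=COC(C)(C)CC1=O
F6 | step 6 | 3-(3-methylbut-2-enyl)-4-{3-[2-methoxy-4-(triisopropylsilyloxy)phenyl]propyl}-1,2-oxaborol-2(5H)-ol | CC(C)=CCC1=C(CCCc2ccc(O[Si](C(C)C)(C(C)C)C(C)C)cc2OC)COB1O
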